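Ring A of the flavone is taken apart across C5–C6, C4a–C8a and C8–C8a. The feature exploited is the C6 methoxy group para to the C8a oxygen, flanked by the C7 and C8 methoxy groups and by C5–H, which is the pattern a chromium carbene benzannulation leaves behind. In one operation a (Z)-1,2-dimethoxyvinyl(methoxy)carbene complex of Cr(CO)5, one of its CO ligands and the terminal alkyne of a silyl-protected 1-arylpenta-1,4-diyn-3-ol should merge into the fully substituted ring A phenol, which already carries C4 as a carbinol and C2–C3 as an alkyne. Desilylation, oxidation and amine-mediated closure of ring C finish the synthesis.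

Key step: step 5

Remark on stereochemistry: the carbinol carbon of 8 and of 11–16 is racemic and is written without a descriptor; it becomes the C4 carbonyl carbon in step 7, and the target has no stereocentre.
Assumption: 1 is used as the pure Z isomer; its geometry only affects the rate of ring closure, because it vanishes when ring A becomes aromatic.

Step 1
Reactants: 1 (Z)-1,2-dimethoxyethene; 2 chromium hexacarbonyl
Product: 5 pentacarbonyl[(Z)-1,2-dimethoxyvinyl(methoxy)carbene]chromium, via vinyllithium 3 (not isolated), via lithium acylpentacarbonylchromate 4 (not isolated)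
Conditions: t-BuLi, THF, −78 °C; Cr(CO)6, THF, −78 to 0 °C; then Me3OBF4, CH2Cl2, 0 °C
Reagents that add atoms: trimethyloxonium tetrafluoroborate, C[O+](C)C.F[B-](F)(F)F
Why: Fischer carbene synthesis, in which the vinylic C–H next to oxygen is lithiated with retention of the cis geometry, the vinyllithium adds to a CO ligand to give an acylchromate, and the oxonium salt methylates its oxygen; α-alkoxyvinyllithium reagents are established partners in this sequence.

Step 2
Reactants: 6 4-ethynyl-1,2-dimethoxybenzene
Product: 9 3-(3,4-dimethoxyphenyl)prop-2-ynal, via lithium acetylide 7 (not isolated), via lithium aminoalkoxide 8 (not isolated)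
Conditions: n-BuLi, THF, −78 °C; DMF, −78 °C to rt; inverse quench into cold 10% aq. KH2PO4/MTBE
Reagents that add atoms: N,N-dimethylformamide, CN(C)C=O
Why: Formylation of a lithium acetylide with DMF, in which the tetrahedral adduct 8 survives until the inverse quench into phosphate buffer, which releases the ynal while keeping dimethylamine protonated so that it cannot add to the triple bond.

Step 3
Reactants: 9 3-(3,4-dimethoxyphenyl)prop-2-ynal; 10 ethynylmagnesium bromide
Product: 12 rac-1-(3,4-dimethoxyphenyl)penta-1,4-diyn-3-ol, via bromomagnesium alkoxide 11 (not isolated)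
Conditions: THF, −20 to 0 °C; sat. aq. NH4Cl
Reagents that add atoms: none
Why: 1,2-Addition of an alkynyl Grignard reagent to an aldehyde, where the hard acetylide attacks the formyl carbon and not the ynal β-carbon; the new carbinol stereocentre is formed as a racemate on purpose, because step 7 oxidises it away.

Step 4
Reactants: 12 rac-1-(3,4-dimethoxyphenyl)penta-1,4-diyn-3-ol
Product: 13 rac-tert-butyl{[1-(3,4-dimethoxyphenyl)penta-1,4-diyn-3-yl]oxy}dimethylsilane
Conditions: TBSCl, imidazole, DMF, 0 °C to rt
Reagents that add atoms: tert-butyldimethylsilyl chloride, CC(C)(C)[Si](C)(C)Cl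
Why: Imidazole-promoted silylation of a secondary alcohol under weakly basic conditions that should not isomerise the skipped diyne; the bulky silyl ether later prevents trapping of the ketene by the hydroxyl and reinforces the alkyne regiochemistry.

Step 5
Reactants: 5 pentacarbonyl[(Z)-1,2-dimethoxyvinyl(methoxy)carbene]chromium; 13 rac-tert-butyl{[1-(3,4-dimethoxyphenyl)penta-1,4-diyn-3-yl]oxy}dimethylsilane
Product: 15 rac-6-[1-(tert-butyldimethylsilyloxy)-3-(3,4-dimethoxyphenyl)prop-2-yn-1-yl]-2,3,4-trimethoxyphenol, via Cr(CO)3-bound phenol 14 (not isolated)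
Conditions: 13 (1.3 equiv), degassed THF (0.05 M), 50 °C, Ar; then air, Et2O, daylight, rt
Reagents that add atoms: none
Why: Proposed new method: thermal loss of one CO ligand from 5 lets the terminal alkyne of 13 coordinate and insert into the Cr=C bond with its CH carbon bonding to the carbene carbon (C5–C6), and CO insertion at the new carbene carbon then gives a chromium-bound dienylketene (C4a–C8a). Ring A closes by 6π-electrocyclisation of this ketene onto the methoxy-bearing vinyl terminus (C8–C8a), and tautomerisation of the cyclohexadienone gives the phenol as its Cr(CO)3 complex 14, from which air releases 15. The closest known reaction is the Dötz benzannulation of alkenyl(methoxy)carbene chromium complexes, α-alkoxyvinyl ones included, with terminal alkynes; a vinyl group with methoxy groups on both carbons is untested, but its β-hydrogen sits cis to the carbene carbon as in the well-behaved trans-propenyl complexes. No stereocentre is formed and the racemic carbinol carbon of 13 is not touched. The step needs regioselectivity, which the usual steric rule for terminal alkynes supplies by placing the silyloxy-bearing carbon next to the new hydroxyl, and chemoselectivity for the terminal over the internal aryl alkyne, which rests on its far faster insertion, on the excess of 13 and on the one-carbon spacer that rules out an intramolecular second insertion. An oxidative work-up with (NH4)2Ce(NO3)6 is avoided because it would turn the para-methoxyphenol into a quinone.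

Step 6
Reactants: 15 rac-6-[1-(tert-butyldimethylsilyloxy)-3-(3,4-dimethoxyphenyl)prop-2-yn-1-yl]-2,3,4-trimethoxyphenol
Product: 16 rac-6-[3-(3,4-dimethoxyphenyl)-1-hydroxyprop-2-yn-1-yl]-2,3,4-trimethoxyphenol
Conditions: TBAF (1.2 equiv), AcOH (1.2 equiv), THF, 0 °C to rt
Reagents that add atoms: none
Why: Fluoride-driven cleavage of a silyl ether, buffered with acetic acid so that no phenoxide is present to attack the alkyne or to expel the benzylic oxygen as an o-quinone methide.

Step 7
Reactants: 16 rac-6-[3-(3,4-dimethoxyphenyl)-1-hydroxyprop-2-yn-1-yl]-2,3,4-trimethoxyphenol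
Product: 17 3-(3,4-dimethoxyphenyl)-1-(2-hydroxy-3,4,5-trimethoxyphenyl)prop-2-yn-1-one
Conditions: activated MnO2 (excess), CH2Cl2, rt
Reagents that add atoms: none
Why: Heterogeneous MnO2 oxidation, selective under neutral conditions for the doubly activated benzylic and propargylic alcohol; the ketone formed is stabilised by a hydrogen bond to the ortho hydroxyl, and the racemic stereocentre disappears.

Step 8
Reactants: 17 3-(3,4-dimethoxyphenyl)-1-(2-hydroxy-3,4,5-trimethoxyphenyl)prop-2-yn-1-one
Product: 19 2-(3,4-dimethoxyphenyl)-6,7,8-trimethoxy-4H-chromen-4-one, via enaminone 18 (not isolated)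
Conditions: Et2NH (3 equiv), EtOH, rt to 50 °C
Reagents that add atoms: none
Why: Amine-mediated cycloisomerisation of an o-hydroxyaryl ynone, in which aza-Michael addition of Et2NH gives the β-enaminone 18 and the phenol then displaces the amine at the same carbon by addition–elimination; this can only close the six-membered pyranone (net 6-endo O1–C2 bond formation) and so avoids the 5-exo aurone pathway seen with carbonate bases.

Compound list
1 | (Z)-1,2-dimethoxyethene | CO/C=C\OC | starting material
2 | chromium hexacarbonyl, Cr(CO)6 | O=C=[Cr](=C=O)(=C=O)(=C=O)(=C=O)=C=O | starting material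
3 | (Z)-1,2-dimethoxyvinyllithium | CO/C=C(\OC)[Li] | intermediate (not isolated)
4 | lithium pentacarbonyl[(Z)-2,3-dimethoxyprop-2-enoyl]chromate | [Li+].CO/C=C(\OC)C([O-])=[Cr](=C=O)(=C=O)(=C=O)(=C=O)=C=O | intermediate (not isolated)
5 | pentacarbonyl[(Z)-1,2-dimethoxyvinyl(methoxy)carbene]chromium | CO/C=C(\OC)C(OC)=[Cr](=C=O)(=C=O)(=C=O)(=C=O)=C=O | intermediate
6 | 4-ethynyl-1,2-dimethoxybenzene | C#Cc1ccc(OC)c(OC)c1 | starting material
7 | lithium (3,4-dimethoxyphenyl)acetylide | [Li]C#Cc1ccc(OC)c(OC)c1 | intermediate (not isolated)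
8 | rac-lithium 1-(dimethylamino)-3-(3,4-dimethoxyphenyl)prop-2-yn-1-olate | [Li+].CN(C)C([O-])C#Cc1ccc(OC)c(OC)c1 | intermediate (not isolated)
9 | 3-(3,4-dimethoxyphenyl)prop-2-ynal | O=CC#Cc1ccc(OC)c(OC)c1 | intermediate
10 | ethynylmagnesium bromide | C#C[Mg]Br | starting material
11 | rac-bromomagnesium 1-(3,4-dimethoxyphenyl)penta-1,4-diyn-3-olate | C#CC(O[Mg]Br)C#Cc1ccc(OC)c(OC)c1 | intermediate (not isolated)
12 | rac-1-(3,4-dimethoxyphenyl)penta-1,4-diyn-3-ol | C#CC(O)C#Cc1ccc(OC)c(OC)c1 | intermediate
13 | rac-tert-butyl{[1-(3,4-dimethoxyphenyl)penta-1,4-diyn-3-yl]oxy}dimethylsilane | C#CC(O[Si](C)(C)C(C)(C)C)C#Cc1ccc(OC)c(OC)c1 | intermediate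
14 | tricarbonylchromium complex of 15, Cr(CO)3 bound η6 to ring A (written as a separate fragment) | Oc1c(OC)c(OC)c(OC)cc1C(O[Si](C)(C)C(C)(C)C)C#Cc1ccc(OC)c(OC)c1.O=C=[Cr](=C=O)=C=O | intermediate (not isolated)
15 | rac-6-[1-(tert-butyldimethylsilyloxy)-3-(3,4-dimethoxyphenyl)prop-2-yn-1-yl]-2,3,4-trimethoxyphenol | Oc1c(OC)c(OC)c(OC)cc1C(O[Si](C)(C)C(C)(C)C)C#Cc1ccc(OC)c(OC)c1 | intermediate
16 | rac-6-[3-(3,4-dimethoxyphenyl)-1-hydroxyprop-2-yn-1-yl]-2,3,4-trimethoxyphenol | Oc1c(OC)c(OC)c(OC)cc1C(O)C#Cc1ccc(OC)c(OC)c1 | intermediate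
17 | 3-(3,4-dimethoxyphenyl)-1-(2-hydroxy-3,4,5-trimethoxyphenyl)prop-2-yn-1-one | Oc1c(OC)c(OC)c(OC)cc1C(=O)C#Cc1ccc(OC)c(OC)c1 | intermediate
18 | (E)-3-(diethylamino)-3-(3,4-dimethoxyphenyl)-1-(2-hydroxy-3,4,5-trimethoxyphenyl)prop-2-en-1-one | CCN(CC)/C(c1ccc(OC)c(OC)c1)=C/C(=O)c1cc(OC)c(OC)c(OC)c1O | intermediate (not isolated)
19 | 2-(3,4-dimethoxyphenyl)-6,7,8-trimethoxy-4H-chromen-4-one | COc1ccc(-c2cc(=O)c3cc(OC)c(OC)c(OC)c3o2)cc1OC | target

Total step count: 8. Longest linear sequence: 7 steps (steps 2 to 8, from 6); the carbene branch (step 1) joins at step 5.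

Steps most likely to fail

Step 5. The cascade may stall or divert: slow CO loss from the donor-stabilised carbene, alkyne insertion without CO insertion (five-membered ring products), alkyne oligomerisation, or ionisation of the benzylic silyloxy group on the Cr(CO)3-bound phenol. The fallback uses known chemistry, sets out from 6 and comes back at 16; ring A is then taken from a commercial arene instead of being built. 2,3,4-Trimethoxyphenol, whose only free ortho position is C6, is ortho-formylated with MgCl2, Et3N and paraformaldehyde in MeCN at reflux to 2-hydroxy-3,4,5-trimethoxybenzaldehyde F1. Acetylide 7, made from 6 with n-BuLi as in step 2 and used in 2.3 equiv because the first equivalent is consumed by the phenol, is added to F1 in THF at −78 to 0 °C. Work-up with NH4Cl gives 16, and the route continues with step 7.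

Step 1. Lithium methoxide may be lost from vinyllithium 3 by β-elimination (lithium and the β-methoxy group are anti) while it adds slowly to the sparingly soluble Cr(CO)6, or the lithiation may be incomplete. The fallback sets out from 2 and comes back at 5; the acyl group is brought in as an electrophile, so no vinyl anion is needed. Methyl methoxyacetate is formylated with methyl formate and NaH in THF to sodium (Z)-2,3-dimethoxy-3-oxoprop-1-en-1-olate F2, which is O-methylated with Me2SO4 in DMF to methyl (Z)-2,3-dimethoxyprop-2-enoate F3. LiOH in THF/water followed by acidification gives (Z)-2,3-dimethoxyprop-2-enoic acid F4, and (COCl)2 with catalytic DMF gives (Z)-2,3-dimethoxyprop-2-enoyl chloride F5. Compound 2 is reduced with KC8 (2 equiv, THF, −78 °C to rt) to dipotassium pentacarbonylchromate K2Cr(CO)5 F6, which is acylated by F5 at −78 °C to potassium pentacarbonyl[(Z)-2,3-dimethoxyprop-2-enoyl]chromate F7. Methylation of F7 with Me3OBF4 in CH2Cl2 at 0 °C gives 5.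

Step 7. Over-oxidation of the electron-rich para-methoxyphenol (oxidative demethylation to a quinone, or oxidative coupling) may compete with oxidation of the alcohol. The fallback sets out from 15 and comes back at 17; the phenol is masked before the oxidation. MOMCl and iPr2NEt in CH2Cl2 convert 15 into rac-tert-butyl{[3-(3,4-dimethoxyphenyl)-1-[3,4,5-trimethoxy-2-(methoxymethoxy)phenyl]prop-2-yn-1-yl]oxy}dimethylsilane F8. TBAF in THF gives rac-3-(3,4-dimethoxyphenyl)-1-[3,4,5-trimethoxy-2-(methoxymethoxy)phenyl]prop-2-yn-1-ol F9, which MnO2 or Dess–Martin periodinane oxidises to 3-(3,4-dimethoxyphenyl)-1-[3,4,5-trimethoxy-2-(methoxymethoxy)phenyl]prop-2-yn-1-one F10. Brief treatment with HCl in MeOH at 0 °C removes the acetal and returns 17, which goes on to step 8.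

Further compounds
F1 | step 5 | 2-hydroxy-3,4,5-trimethoxybenzaldehyde | O=Cc1cc(OC)c(OC)c(OC)c1O
F2 | step 1 | sodium (Z)-2,3-dimethoxy-3-oxoprop-1-en-1-olate | [Na+].[O-]/C=C(\OC)C(=O)OC
F3 | step 1 | methyl (Z)-2,3-dimethoxyprop-2-enoate | CO/C=C(\OC)C(=O)OC
F4 | step 1 | (Z)-2,3-dimethoxyprop-2-enoic acid | CO/C=C(\OC)C(=O)O
F5 | step 1 | (Z)-2,3-dimethoxyprop-2-enoyl chloride | CO/C=C(\OC)C(=O)Cl
F6 | step 1 | dipotassium pentacarbonylchromate, K2Cr(CO)5 | [K+].[K+].O=C=[Cr-2](=C=O)(=C=O)(=C=O)=C=O
F7 | step 1 | potassium pentacarbonyl[(Z)-2,3-dimethoxyprop-2-enoyl]chromate | [K+].CO/C=C(\OC)C([O-])=[Cr](=C=O)(=C=O)(=C=O)(=C=O)=C=O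
F8 | step 7 | rac-tert-butyl{[3-(3,4-dimethoxyphenyl)-1-[3,4,5-trimethoxy-2-(methoxymethoxy)phenyl]prop-2-yn-1-yl]oxy}dimethylsilane | COCOc1c(OC)c(OC)c(OC)cc1C(O[Si](C)(C)C(C)(C)C)C#Cc1ccc(OC)c(OC)c1
F9 | step 7 | rac-3-(3,4-dimethoxyphenyl)-1-[3,4,5-trimethoxy-2-(methoxymethoxy)phenyl]prop-2-yn-1-ol | COCOc1c(OC)c(OC)c(OC)cc1C(O)C#Cc1ccc(OC)c(OC)c1
F10 | step 7 | 3-(3,4-dimethoxyphenyl)-1-[3,4,5-trimethoxy-2-(methoxymethoxy)phenyl]prop-2-yn-1-one | COCOc1c(OC)c(OC)c(OC)cc1C(=O)C#Cc1ccc(OC)c(OC)c1
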